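Everything rests on disconnecting the C4–C5 bond of ring A (eudesmane numbering). The target shows a C6 hydroxyl anti to the C5–C4 bond and an exocyclic C4=C15 methylene on the carbon bonded to C5, exactly what a β-titanoxy C5 radical leaves after adding to a C4≡C15 alkyne. One titanocene-mediated step therefore opens a C5–C6 epoxide on ring B, closes ring A, sets C5, frees the C6 hydroxyl and installs the methylene. Its precursor is the ring B cyclohexane bearing the upper-face C5–C6 epoxide, the C7 isopropyl group, the C9 4-methoxybenzoate and, on quaternary C10, methyl and pent-4-ynyl; it is assembled from (R)-carvone by an anti SN2′ alkylation.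

Key step: step 11

Remark on numbering: eudesmane numbering is used for ring B throughout (C5–C10; C15 is the methylene carbon); "upper face" is the face of ring B that carries the C7 isopropyl group, and in the target also the C6 and C9 oxygens, the C10 methyl and H5.

Assumption: (5-chloropent-1-yn-1-yl)trimethylsilane (8) is bought as such; the alkyne is carried as its C-silyl derivative because a free alkyne C–H would destroy the Grignard reagent of step 7, and it is released in step 8.

Remark: the radicals of step 11 are transient species, described in its Why line and not numbered.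

Step 1
Reactants: 1 (R)-(−)-carvone
Product: 2 (5R)-2-methyl-5-(propan-2-yl)cyclohex-2-en-1-one (carvotanacetone)
Conditions: H2 (1 atm), RhCl(PPh3)3 (cat.), toluene, rt
Reagents that add atoms: none
Why: Chemoselective homogeneous hydrogenation: RhCl(PPh3)3 reduces the unhindered 1,1-disubstituted isopropenyl alkene and leaves the trisubstituted conjugated alkene, so the carvone stereocentre (the future C7) is carried over untouched.

Step 2
Reactants: 2 (5R)-2-methyl-5-(propan-2-yl)cyclohex-2-en-1-one
Product: 3 (1R,5R)-2-methyl-5-(propan-2-yl)cyclohex-2-en-1-ol (hydroxyl cis to isopropyl)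
Conditions: NaBH4, CeCl3·7H2O, MeOH, −78 → 0 °C
Reagents that add atoms: none
Why: Luche reduction: cerium-assisted 1,2-delivery of hydride along the axial trajectory of the half-chair with an equatorial isopropyl group should give the equatorial alcohol cis to the isopropyl group (the course known for carvone), which sets the future C9 on the upper face.

Step 3
Reactants: 3 (1R,5R)-2-methyl-5-(propan-2-yl)cyclohex-2-en-1-ol
Product: 4 tert-butyl(dimethyl){[(1R,5R)-2-methyl-5-(propan-2-yl)cyclohex-2-en-1-yl]oxy}silane
Conditions: TBSCl, imidazole, DMF, rt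
Reagents that add atoms: tert-butyl(chloro)dimethylsilane, CC(C)(C)[Si](C)(C)Cl
Why: Standard silylation of a secondary alcohol (silyl ether formation), which masks the C9 oxygen through the oxidation, hydride and organometallic steps and touches no stereocentre.

Step 4
Reactants: 4 tert-butyl(dimethyl){[(1R,5R)-2-methyl-5-(propan-2-yl)cyclohex-2-en-1-yl]oxy}silane
Product: 5 (4R,6R)-4-{[tert-butyl(dimethyl)silyl]oxy}-3-methyl-6-(propan-2-yl)cyclohex-2-en-1-one
Conditions: CrO3, 3,5-dimethylpyrazole, CH2Cl2, −20 °C
Reagents that add atoms: chromium trioxide, O=[Cr](=O)=O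
Why: Allylic C–H oxidation with the CrO3–3,5-dimethylpyrazole complex: the ring methylene next to the unsubstituted alkene carbon is the accessible allylic position (the selectivity seen at C7 of steroidal 5-enes), oxygen delivered to the tertiary allylic terminus converges on the same enone by chromate transposition, and the silyloxy-bearing methine is shielded by the silyl group; no stereocentre is formed, and the isopropyl-bearing carbon, now α to the ketone, keeps its more stable equatorial (cis) arrangement.

Step 5
Reactants: 5 (4R,6R)-4-{[tert-butyl(dimethyl)silyl]oxy}-3-methyl-6-(propan-2-yl)cyclohex-2-en-1-one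
Product: 6 (1S,4R,6R)-4-{[tert-butyl(dimethyl)silyl]oxy}-3-methyl-6-(propan-2-yl)cyclohex-2-en-1-ol (hydroxyl cis to isopropyl and to silyloxy)
Conditions: LiBH(s-Bu)3, THF, −78 °C
Reagents that add atoms: none
Why: 1,2-Reduction of a β,β-disubstituted enone by a bulky trialkylborohydride: hydride enters along the equatorial trajectory from the lower face, as in the reduction of 2-alkylcyclohexanones with this reagent, so the new C6 hydroxyl should be pseudo-axial on the upper face, cis to the neighbouring isopropyl group.

Step 6
Reactants: 6 (1S,4R,6R)-4-{[tert-butyl(dimethyl)silyl]oxy}-3-methyl-6-(propan-2-yl)cyclohex-2-en-1-ol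
Product: 7 (1S,4R,6R)-4-{[tert-butyl(dimethyl)silyl]oxy}-3-methyl-6-(propan-2-yl)cyclohex-2-en-1-yl pyridine-2-carboxylate
Conditions: pyridine-2-carboxylic acid, DCC, DMAP (cat.), CH2Cl2, rt
Reagents that add atoms: pyridine-2-carboxylic acid, OC(=O)c1ccccn1
Why: Steglich esterification of the secondary allylic alcohol with retention at C6, installing the chelating picolinoxy leaving group needed for the allylic substitution.

Step 7
Reactants: 7 (1S,4R,6R)-4-{[tert-butyl(dimethyl)silyl]oxy}-3-methyl-6-(propan-2-yl)cyclohex-2-en-1-yl pyridine-2-carboxylate; 8 (5-chloropent-1-yn-1-yl)trimethylsilane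
Product: 10 tert-butyl(dimethyl){[(1R,2R,5R)-2-methyl-5-(propan-2-yl)-2-[5-(trimethylsilyl)pent-4-yn-1-yl]cyclohex-3-en-1-yl]oxy}silane, via Grignard reagent 9 (not isolated)
Conditions: 8, Mg turnings, THF, reflux; CuBr·SMe2, THF, −40 °C; then 7, −40 → 0 °C
Reagents that add atoms: none
Why: Copper-mediated anti SN2′ allylic substitution of a picolinate: the magnesium-chelated picolinoxy group leaves from the upper face of C6 while the alkylcopper reagent bonds to the methyl-bearing γ-carbon (C10) from the lower face, anti to the leaving group and to the neighbouring silyloxy group, which creates the quaternary centre with the chain trans to the C9 oxygen and the C7 isopropyl group and moves the alkene to C5=C6.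

Step 8
Reactants: 10 tert-butyl(dimethyl){[(1R,2R,5R)-2-methyl-5-(propan-2-yl)-2-[5-(trimethylsilyl)pent-4-yn-1-yl]cyclohex-3-en-1-yl]oxy}silane
Product: 11 (1R,2R,5R)-2-methyl-2-(pent-4-yn-1-yl)-5-(propan-2-yl)cyclohex-3-en-1-ol
Conditions: Bu4NF, THF, rt → 50 °C
Reagents that add atoms: none
Why: Fluoride-mediated desilylation cleaves the alkynyl C–Si bond and the hindered silyl ether in one operation and leaves all stereocentres untouched.

Step 9
Reactants: 11 (1R,2R,5R)-2-methyl-2-(pent-4-yn-1-yl)-5-(propan-2-yl)cyclohex-3-en-1-ol
Product: 12 (1R,2S,3R,5R,6S)-2-methyl-2-(pent-4-yn-1-yl)-5-(propan-2-yl)-7-oxabicyclo[4.1.0]heptan-3-ol (upper-face C5–C6 epoxide)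
Conditions: VO(acac)2 (cat.), t-BuOOH, CH2Cl2, rt → 40 °C
Reagents that add atoms: tert-butyl hydroperoxide, CC(C)(C)OO
Why: Hydroxyl-directed epoxidation: the homoallylic C9 hydroxyl binds vanadium and delivers the peroxide oxygen to the alkene face it occupies (through the conformer with an axial C9–O bond), overriding the shielding of that face by the C10 methyl, which sets C5 and C6 with the oxirane on the upper face.

Step 10
Reactants: 12 (1R,2S,3R,5R,6S)-2-methyl-2-(pent-4-yn-1-yl)-5-(propan-2-yl)-7-oxabicyclo[4.1.0]heptan-3-ol; 13 4-methoxybenzoyl chloride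
Product: 14 (1R,2S,3R,5R,6S)-2-methyl-2-(pent-4-yn-1-yl)-5-(propan-2-yl)-7-oxabicyclo[4.1.0]heptan-3-yl 4-methoxybenzoate
Conditions: Et3N, DMAP, CH2Cl2, 0 °C → rt
Reagents that add atoms: none
Why: DMAP-catalysed acylation of the hindered secondary C9 alcohol by the acid chloride under basic conditions that spare the oxirane and the terminal alkyne; the configuration at C9 is retained.

Step 11
Reactants: 14 (1R,2S,3R,5R,6S)-2-methyl-2-(pent-4-yn-1-yl)-5-(propan-2-yl)-7-oxabicyclo[4.1.0]heptan-3-yl 4-methoxybenzoate
Product: 15 (1R,3R,4S,4aS,8aR)-4-hydroxy-8a-methyl-5-methylidene-3-(propan-2-yl)decahydronaphthalen-1-yl 4-methoxybenzoate (target, CNP0107029.1)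
Conditions: Cp2TiCl2 (20 mol %), Mn dust, 2,4,6-collidine·HCl, THF, rt, slow addition of 14
Reagents that add atoms: none
Why: Cp2TiCl (trivalent titanium, formed from Cp2TiCl2 and Mn) binds the oxirane oxygen and transfers one electron, so that the C5–O bond breaks homolytically while the oxygen stays on C6 with unchanged configuration; the secondary C5 radical adds to C4 of the tethered alkyne, and the vinyl radical at C15 is quenched by hydrogen abstraction from THF or by reduction and protonation, collidinium chloride releasing the alcohol and returning Cp2TiCl2. The closest known reaction type is the titanocene-mediated reductive opening of epoxides with radical cyclisation onto alkynes, which gives methylenecycloalkanes bearing a trans β-hydroxyl. Ring A closes in the 6-exo-dig mode, helped by the quaternary C10 in the tether (gem-disubstituent effect). The only new stereocentre, C5, is set by the tether and the titanoxy group: the chain is pseudo-equatorial on the lower face of C10, and C4 bonds axially to the flattened C5 from that same face, anti to the bulky O–TiCp2Cl on C6, which gives the cis ring fusion with H5 syn to the C10 methyl and the C6 oxygen. The step needs cleavage of C5–O and not C6–O, which is favoured because the titanocene sits on the oxirane side remote from the quaternary C10 and ends on the less congested C6 oxygen, and only the C5 radical has a ring-closing pathway. It also needs ring closure to outrun capture of the C5 radical by a second Cp2TiCl, which the low stationary concentration of trivalent titanium under catalytic turnover and slow addition should secure.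

Compound list
1 | (R)-(−)-carvone, (5R)-2-methyl-5-(prop-1-en-2-yl)cyclohex-2-en-1-one | CC1=CC[C@@H](C(C)=C)CC1=O | starting material
2 | (5R)-2-methyl-5-(propan-2-yl)cyclohex-2-en-1-one | CC1=CC[C@@H](C(C)C)CC1=O | intermediate
3 | (1R,5R)-2-methyl-5-(propan-2-yl)cyclohex-2-en-1-ol | CC1=CC[C@@H](C(C)C)C[C@H]1O | intermediate
4 | tert-butyl(dimethyl){[(1R,5R)-2-methyl-5-(propan-2-yl)cyclohex-2-en-1-yl]oxy}silane | CC1=CC[C@@H](C(C)C)C[C@H]1O[Si](C)(C)C(C)(C)C | intermediate
5 | (4R,6R)-4-{[tert-butyl(dimethyl)silyl]oxy}-3-methyl-6-(propan-2-yl)cyclohex-2-en-1-one | CC1=CC(=O)[C@@H](C(C)C)C[C@H]1O[Si](C)(C)C(C)(C)C | intermediate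
6 | (1S,4R,6R)-4-{[tert-butyl(dimethyl)silyl]oxy}-3-methyl-6-(propan-2-yl)cyclohex-2-en-1-ol | CC1=C[C@@H](O)[C@@H](C(C)C)C[C@H]1O[Si](C)(C)C(C)(C)C | intermediate
7 | (1S,4R,6R)-4-{[tert-butyl(dimethyl)silyl]oxy}-3-methyl-6-(propan-2-yl)cyclohex-2-en-1-yl pyridine-2-carboxylate | CC1=C[C@@H](OC(=O)c2ccccn2)[C@@H](C(C)C)C[C@H]1O[Si](C)(C)C(C)(C)C | intermediate
8 | (5-chloropent-1-yn-1-yl)trimethylsilane | C[Si](C)(C)C#CCCCCl | starting material
9 | [5-(trimethylsilyl)pent-4-yn-1-yl]magnesium chloride | C[Si](C)(C)C#CCCC[Mg]Cl | intermediate (not isolated)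
10 | tert-butyl(dimethyl){[(1R,2R,5R)-2-methyl-5-(propan-2-yl)-2-[5-(trimethylsilyl)pent-4-yn-1-yl]cyclohex-3-en-1-yl]oxy}silane | C[Si](C)(C)C#CCCC[C@]1(C)C=C[C@@H](C(C)C)C[C@H]1O[Si](C)(C)C(C)(C)C | intermediate
11 | (1R,2R,5R)-2-methyl-2-(pent-4-yn-1-yl)-5-(propan-2-yl)cyclohex-3-en-1-ol | C#CCCC[C@]1(C)C=C[C@@H](C(C)C)C[C@H]1O | intermediate
12 | (1R,2S,3R,5R,6S)-2-methyl-2-(pent-4-yn-1-yl)-5-(propan-2-yl)-7-oxabicyclo[4.1.0]heptan-3-ol | C#CCCC[C@]1(C)[C@H]2O[C@H]2[C@@H](C(C)C)C[C@H]1O | intermediate
13 | 4-methoxybenzoyl chloride | COc1ccc(cc1)C(Cl)=O | starting material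
14 | (1R,2S,3R,5R,6S)-2-methyl-2-(pent-4-yn-1-yl)-5-(propan-2-yl)-7-oxabicyclo[4.1.0]heptan-3-yl 4-methoxybenzoate | C#CCCC[C@]1(C)[C@H]2O[C@H]2[C@@H](C(C)C)C[C@H]1OC(=O)c3ccc(OC)cc3 | intermediate
15 | (1R,3R,4S,4aS,8aR)-4-hydroxy-8a-methyl-5-methylidene-3-(propan-2-yl)decahydronaphthalen-1-yl 4-methoxybenzoate | C=C1CCC[C@]2(C)[C@H]1[C@@H](O)[C@@H](C(C)C)C[C@H]2OC(=O)c1ccc(OC)cc1 | target

Total step count: 11. Longest linear sequence: 11 steps (1 → 15).

Steps most likely to fail

Step 11. The epoxide may open at the C6–O bond, or the C5 radical may be captured by a second trivalent titanium before it closes ring A, which leads to deoxygenation to the alkene or to simple reduction. The fallback generates the C5 radical from a carbon–bromine bond. It sets out from alcohol 11: acylation with 13 (Et3N, DMAP, CH2Cl2) gives the alkene ester F1. N-Bromosuccinimide in aqueous 1,2-dimethoxyethane at 0 °C should then add bromine to the lower face, away from the pseudo-axial C10 methyl, and water trans-diaxially at C6 (the course followed by steroidal 5-enes), giving the bromohydrin F2 with bromine on C5 (lower face) and hydroxyl on C6 (upper face). Slow addition of Bu3SnH and AIBN in benzene at 80 °C forms the C5 radical at a fixed position, closes ring A by the same 6-exo-dig addition and comes back to the route at target 15.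

Step 7. The organocopper reagent may substitute at the α-carbon (C6), attack the ester carbonyl, or fail to bond to the fully substituted, silyloxy-flanked γ-carbon, so that the quaternary centre is not formed. The fallback is a sigmatropic route that fixes the same configuration by suprafacial transfer. It sets out from enone 5: Luche reduction (NaBH4, CeCl3·7H2O, MeOH) should give the pseudo-equatorial allylic alcohol F3, the C6 epimer of 6 with the hydroxyl on the lower face. Johnson–Claisen rearrangement (triethyl orthoacetate, cat. propanoic acid, 140 °C) delivers the two-carbon unit to the lower face of C10 and gives the ethyl ester F4. LiAlH4 in THF gives the primary alcohol F5, and I2, PPh3 and imidazole give the iodide F6. Alkylation of the lithium derivative of 1-(trimethylsilyl)propyne (n-BuLi, THF, −78 °C) with F6 completes the five-carbon chain and comes back to the route at 10.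

Step 4. Oxidation may occur at the silyloxy-bearing allylic C–H (loss of the protected oxygen and return to enone 2), or the hindered methylene may be over-oxidised or converted poorly. The fallback introduces the C6 oxygen by epoxide chemistry and oxidative allylic transposition. It sets out from alcohol 3: hydroxyl-directed epoxidation (mCPBA, NaHCO3, CH2Cl2, 0 °C) gives the cis-epoxy alcohol F7, and silylation (TBSCl, imidazole, DMF) gives the silyl ether F8. Sodium phenylselenide, PhSeNa, made from (PhSe)2 and NaBH4 in EtOH at reflux, opens the oxirane trans-diaxially at the secondary carbon to give the hydroxy selenide F9. H2O2 (THF, 0 °C → rt) oxidises it to the selenoxide F10, which eliminates away from the carbinol carbon to give the tertiary allylic alcohol F11. Babler–Dauben oxidative transposition with pyridinium chlorochromate (C5H5NH[CrO3Cl], CH2Cl2, rt) comes back to the route at enone 5.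

Further compounds
F1 | step 11 | 4-methoxybenzoate of alcohol 11, (1R,2R,5R)-2-methyl-2-(pent-4-yn-1-yl)-5-(propan-2-yl)cyclohex-3-en-1-yl 4-methoxybenzoate | C#CCCC[C@]1(C)C=C[C@@H](C(C)C)C[C@H]1OC(=O)c2ccc(OC)cc2
F2 | step 11 | bromohydrin of F1 with bromine on C5 (lower face) and hydroxyl on C6 (upper face), trans-diaxial | C#CCCC[C@]1(C)[C@H](Br)[C@@H](O)[C@@H](C(C)C)C[C@H]1OC(=O)c2ccc(OC)cc2
F3 | step 7 | carbinol epimer of 6, hydroxyl trans to the isopropyl group, (1R,4R,6R)-4-{[tert-butyl(dimethyl)silyl]oxy}-3-methyl-6-(propan-2-yl)cyclohex-2-en-1-ol | CC1=C[C@H](O)[C@@H](C(C)C)C[C@H]1O[Si](C)(C)C(C)(C)C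
F4 | step 7 | ethyl ester with the CH2CO2Et group on C10 in place of the chain of 10 (lower face, same ring and stereocentres as 10) | CCOC(=O)C[C@]1(C)C=C[C@@H](C(C)C)C[C@H]1O[Si](C)(C)C(C)(C)C
F5 | step 7 | primary alcohol from F4, 2-hydroxyethyl group on C10 | OCC[C@]1(C)C=C[C@@H](C(C)C)C[C@H]1O[Si](C)(C)C(C)(C)C
F6 | step 7 | primary iodide from F5, 2-iodoethyl group on C10 | ICC[C@]1(C)C=C[C@@H](C(C)C)C[C@H]1O[Si](C)(C)C(C)(C)C
F7 | step 4 | cis-epoxy alcohol from 3, oxirane on the methyl-bearing alkene, syn to the hydroxyl and to the isopropyl group | C[C@]12O[C@H]1C[C@@H](C(C)C)C[C@H]2O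
F8 | step 4 | tert-butyldimethylsilyl ether of F7 | C[C@]12O[C@H]1C[C@@H](C(C)C)C[C@H]2O[Si](C)(C)C(C)(C)C
F9 | step 4 | hydroxy selenide from F8, tertiary hydroxyl on the upper face and phenylselanyl group on the neighbouring secondary carbon on the lower face | C[C@]1(O)[C@H]([Se]c2ccccc2)C[C@@H](C(C)C)C[C@H]1O[Si](C)(C)C(C)(C)C
F10 | step 4 | selenoxide of F9 (configuration at selenium not defined) | C[C@]1(O)[C@H]([Se](=O)c2ccccc2)C[C@@H](C(C)C)C[C@H]1O[Si](C)(C)C(C)(C)C
F11 | step 4 | tertiary allylic alcohol from F10, hydroxyl on the methyl-bearing carbon (upper face) and the alkene between the next two ring carbons | C[C@]1(O)C=C[C@@H](C(C)C)C[C@H]1O[Si](C)(C)C(C)(C)C
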